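**Plan**
- Retrosynthesis first opens the (Z)-butylidene butenolide: the enol-lactone C–O bond, then the bond between the ring alkene carbon and the ylidene carbon (enol triflate plus pent-1-yne). It then cuts the spiro-phthalide (aryl–C8 bond and lactone acyl C–O), the C7–propyl bond, and last the two cyclohexene σ-bonds C1–C2 and C5–C6.
- Enabling feature: the cyclohexene whose C=C carries the butenolide carbonyl carbon and a carbon that was oxygen-bearing (a masked β-keto ester), cis-fused to the four-membered ring. This is the adduct pattern of cyclobut-2-en-1-one with a 1-(methoxycarbonyl)-2-silyloxybuta-1,3-diene.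
- Forward order of rings: the four-membered ring is bought, the cyclohexene is closed by [4+2], the phthalide by aryl addition and lactonization, and the butenolide last by alkyne cycloisomerization.
- Stereochemistry: both ring-fusion centres and the absolute configuration come from the oxazaborolidine-catalysed cycloaddition. C7 is set by convex-face hydroboration, the spiro centre by convex-face aryl addition, and the Z alkene by anti oxymetalation.

Key step: step 6

Remark on numbering: the bicyclo[4.2.0]octane numbering of 11 is kept for all later compounds (C1 and C6 ring fusion, ester carbon on C2, oxygen on C3, C7 next to C6, C8 next to C1).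

Assumption: one enantiomer of the prolinol-derived catalyst is taken to expose the enone face that leads to (1R,6R)-11; both enantiomers are equally available, and the one required is assigned by a test reaction.

**Route**

Step 1
Reactants: 1 3-oxocyclobutane-1-carboxylic acid
Product: 2 3-bromocyclobutan-1-one
Conditions: HgO, Br2, MgSO4, CH2Cl2, reflux
Reagents that add atoms: bromine, BrBr
Why: Hunsdiecker-type bromodecarboxylation (Cristol–Firth variant), in which the acyl hypobromite formed via the carboxylate of divalent mercury fragments by a radical chain to CO2 and a cyclobutyl radical that abstracts bromine, the ketone being inert.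

Step 2
Reactants: 2 3-bromocyclobutan-1-one
Product: 3 cyclobut-2-en-1-one
Conditions: n-Bu3N, neat, rt; vacuum transfer into a −78 °C trap; used as a cold CH2Cl2 solution
Reagents that add atoms: none
Why: E1cB dehydrobromination of a β-bromo ketone by a tertiary amine whose hydrobromide is non-volatile, so that the strained enone can be distilled off cold and used before it polymerizes.

Step 3
Reactants: 4 methyl acetate; 5 acrolein
Product: 7 methyl 3-hydroxypent-4-enoate, via lithium enolate of methyl acetate 6 (not isolated)
Conditions: LiN(i-Pr)2, THF, −78 °C; then 5, −78 °C; 1 M HCl quench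
Reagents that add atoms: none
Why: Aldol addition of an ester lithium enolate to an enal, which at −78 °C goes 1,2 at the aldehyde; the carbinol centre is formed racemic and is removed by the next oxidation.

Step 4
Reactants: 7 methyl 3-hydroxypent-4-enoate
Product: 8 methyl 3-oxopent-4-enoate
Conditions: Dess–Martin periodinane, CH2Cl2, 0 °C to rt; used directly
Reagents that add atoms: none
Why: Dess–Martin oxidation of the allylic alcohol under neutral, non-aqueous conditions should give the sensitive vinyl β-keto ester without conjugate addition.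

Step 5
Reactants: 8 methyl 3-oxopent-4-enoate
Product: 9 methyl (2Z)-3-[(tert-butyldimethylsilyl)oxy]penta-2,4-dienoate
Conditions: TBSOTf, Et3N, CH2Cl2, −78 to 0 °C
Reagents that add atoms: tert-butyldimethylsilyl trifluoromethanesulfonate, CC(C)(C)[Si](C)(C)OS(=O)(=O)C(F)(F)F
Why: O-Silylation of a β-keto ester under soft enolization, where C2 is the only enolizable position and silylation of the internally chelated enol should favour the Z silyl enol ether, which has the ester on the outside of the s-cis diene (any E isomer should be inert in step 6).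

Step 6
Reactants: 3 cyclobut-2-en-1-one; 9 methyl (2Z)-3-[(tert-butyldimethylsilyl)oxy]penta-2,4-dienoate
Product: 11 methyl (1R,6R)-3-hydroxy-7-oxobicyclo[4.2.0]oct-2-ene-2-carboxylate, via silyl enol ether cycloadduct 10 (not isolated)
Conditions: 3,3-diphenyl-1-(o-tolyl)tetrahydro-1H,3H-pyrrolo[1,2-c][1,3,2]oxazaborole (15 mol %, of the handedness required for 11), AlBr3 (12 mol %), CH2Cl2, −78 °C; then 1 M HCl, THF, 0 °C
Reagents that add atoms: none
Why: The boron of the AlBr3-activated oxazaborolidine binds the cyclobutenone carbonyl and lowers its LUMO, and the diene adds in a concerted but asynchronous [4+2] in which the bond from the ester-bearing C2 of 9 to the enone β-carbon runs ahead of the bond from the CH2 terminus to the α-carbon. The closest known reaction type is the oxazaborolidinium-catalysed Diels–Alder reaction of cyclic enones, cyclobutenone included, with 2-silyloxy dienes, and this ester-substituted diene is a new partner within that class. The cyclohexene ring closes by intermolecular [4+2] cycloaddition, suprafacial on both partners, with its two σ-bonds (C1–C2 and C5–C6) formed in the one step. C1 and C6 come out cis because the dienophile is a cis ring alkene, their absolute configuration is set by the catalyst, whose aryl groups shield one face of the bound enone, and the transient C2 centre (endo approach) is erased when 10 is hydrolysed to the enolized β-keto ester. The step needs the regiochemistry that puts the ester carbon next to the former β-carbon, an endo cis fusion and one enantioface; the silyloxy group on C3 of 9, which makes C2 the nucleophilic diene terminus, secures the first, the chiral Lewis acid the others, and ring strain makes the dienophile reactive enough at −78 °C for this push–pull diene.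

Step 7
Reactants: 11 methyl (1R,6R)-3-hydroxy-7-oxobicyclo[4.2.0]oct-2-ene-2-carboxylate
Product: 12 methyl (1R,6R)-3-methoxy-7-oxobicyclo[4.2.0]oct-2-ene-2-carboxylate
Conditions: Me2SO4, Cs2CO3, DMF, 0 °C to rt
Reagents that add atoms: dimethyl sulfate, COS(=O)(=O)OC
Why: O-Alkylation of a β-keto ester enolate, in which the cesium enolate in DMF takes the hard electrophile on oxygen, C-methylation at C2 is hindered by the adjacent ring-fusion carbon, and carbonate is too weak to enolize the cyclobutanone.

Step 8
Reactants: 12 methyl (1R,6R)-3-methoxy-7-oxobicyclo[4.2.0]oct-2-ene-2-carboxylate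
Product: 14 methyl (1R,6R)-3-methoxy-7-(trifluoromethylsulfonyloxy)bicyclo[4.2.0]octa-2,7-diene-2-carboxylate, via potassium cyclobutenolate 13 (not isolated)
Conditions: KN(SiMe3)2, THF, −78 °C; then PhNTf2, −78 to 0 °C
Reagents that add atoms: N-phenylbis(trifluoromethanesulfonimide), O=S(=O)(N(c1ccccc1)S(=O)(=O)C(F)(F)F)C(F)(F)F
Why: Kinetic enolization and O-triflation, in which the hindered amide base removes a proton from the unhindered C8 methylene and not the ring-fusion C6–H (the γ-protons of the vinylogous carbonate are far less acidic) and the enolate is sulfonylated on oxygen.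

Step 9
Reactants: 14 methyl (1R,6R)-3-methoxy-7-(trifluoromethylsulfonyloxy)bicyclo[4.2.0]octa-2,7-diene-2-carboxylate
Product: 15 methyl (1R,6R)-3-methoxy-7-propylbicyclo[4.2.0]octa-2,7-diene-2-carboxylate
Conditions: n-PrZnBr, Pd(dppf)Cl2 (5 mol %), THF, rt
Reagents that add atoms: n-propylzinc bromide, CCC[Zn]Br
Why: Negishi coupling, in which zerovalent palladium adds oxidatively to the alkenyl C–OTf bond, propyl is transferred from zinc and reductive elimination outruns β-hydride elimination with the wide-bite-angle diphosphine, the ester and enol ether being inert to the organozinc.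

Step 10
Reactants: 15 methyl (1R,6R)-3-methoxy-7-propylbicyclo[4.2.0]octa-2,7-diene-2-carboxylate
Product: 17 methyl (1R,6S,7R,8S)-8-hydroxy-3-methoxy-7-propylbicyclo[4.2.0]oct-2-ene-2-carboxylate, via B-alkyl-9-borabicyclo[3.3.1]nonane 16 (not isolated)
Conditions: 9-BBN, THF, 0 °C to rt; then NaBO3·4H2O, H2O, rt
Reagents that add atoms: sodium perborate, [Na+].[Na+].O[B-]1(O)OO[B-](O)(O)OO1
Why: Hydroboration–oxidation, in which 9-BBN adds syn across the strained trisubstituted cyclobutene with boron on the less substituted C8 and hydrogen on C7, both from the convex face (the face of the ring-fusion hydrogens), which sets C7 with propyl on the concave face, and oxidation replaces boron by OH with retention while the tetrasubstituted push–pull alkene and the ester stay untouched.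

Step 11
Reactants: 17 methyl (1R,6S,7R,8S)-8-hydroxy-3-methoxy-7-propylbicyclo[4.2.0]oct-2-ene-2-carboxylate
Product: 18 methyl (1R,6S,7R)-3-methoxy-8-oxo-7-propylbicyclo[4.2.0]oct-2-ene-2-carboxylate
Conditions: Dess–Martin periodinane, NaHCO3, CH2Cl2, 0 °C; used at once
Reagents that add atoms: none
Why: Dess–Martin oxidation buffered with NaHCO3 converts the secondary cyclobutanol into the ketone without a base strong enough to epimerize the adjacent C7 centre.

Step 12
Reactants: 18 methyl (1R,6S,7R)-3-methoxy-8-oxo-7-propylbicyclo[4.2.0]oct-2-ene-2-carboxylate; 19 methyl 2-iodobenzoate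
Product: 22 methyl (1R,6S,7R,8R)-3-methoxy-3'-oxo-7-propyl-3'H-spiro[bicyclo[4.2.0]oct-2-ene-8,1'-[2]benzofuran]-2-carboxylate, via 2-(methoxycarbonyl)phenylmagnesium chloride 20 (not isolated), via chloromagnesium tertiary alkoxide 21 (not isolated)
Conditions: 19, i-PrMgCl·LiCl, THF, −40 °C; then 18, LaCl3·2LiCl, −40 °C to rt; cold 1 M HCl work-up
Reagents that add atoms: none
Why: Iodine–magnesium exchange followed by Grignard 1,2-addition and lactonization, in which the ester-bearing arylmagnesium reagent adds to the strain-activated ketone faster than it enolizes it (helped by LaCl3·2LiCl), from the convex face anti to both the six-membered ring and the C7 propyl group, which sets the spiro centre with aryl exo and oxygen endo, before the alkoxide acylates itself on the ortho ester to close the phthalide.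

Step 13
Reactants: 22 methyl (1R,6S,7R,8R)-3-methoxy-3'-oxo-7-propyl-3'H-spiro[bicyclo[4.2.0]oct-2-ene-8,1'-[2]benzofuran]-2-carboxylate
Product: 23 methyl (1R,6S,7R,8R)-3-hydroxy-3'-oxo-7-propyl-3'H-spiro[bicyclo[4.2.0]oct-2-ene-8,1'-[2]benzofuran]-2-carboxylate
Conditions: 2 M HCl, THF, 40 °C
Reagents that add atoms: water, O
Why: Acid hydrolysis of a vinylogous carbonate (protonation at C2, addition of water at C3, loss of methanol) returns the enolized β-keto ester, while the phthalide and the methyl ester are stable to dilute aqueous acid.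

Step 14
Reactants: 23 methyl (1R,6S,7R,8R)-3-hydroxy-3'-oxo-7-propyl-3'H-spiro[bicyclo[4.2.0]oct-2-ene-8,1'-[2]benzofuran]-2-carboxylate
Product: 24 methyl (1R,6S,7R,8R)-3'-oxo-7-propyl-3-(trifluoromethylsulfonyloxy)-3'H-spiro[bicyclo[4.2.0]oct-2-ene-8,1'-[2]benzofuran]-2-carboxylate
Conditions: Tf2O, i-Pr2NEt, CH2Cl2, −78 °C
Reagents that add atoms: trifluoromethanesulfonic anhydride, O=S(=O)(OS(=O)(=O)C(F)(F)F)C(F)(F)F
Why: O-Triflation of the enolized β-keto ester with Tf2O and a hindered amine at low temperature is standard and gives the ring-constrained β-triflyloxy enoate, no other acidic or nucleophilic site being present.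

Step 15
Reactants: 24 methyl (1R,6S,7R,8R)-3'-oxo-7-propyl-3-(trifluoromethylsulfonyloxy)-3'H-spiro[bicyclo[4.2.0]oct-2-ene-8,1'-[2]benzofuran]-2-carboxylate; 25 pent-1-yne
Product: 26 methyl (1R,6S,7R,8R)-3'-oxo-3-(pent-1-yn-1-yl)-7-propyl-3'H-spiro[bicyclo[4.2.0]oct-2-ene-8,1'-[2]benzofuran]-2-carboxylate
Conditions: Pd(PPh3)2Cl2 (5 mol %), CuI (10 mol %), Et3N, DMF, rt
Reagents that add atoms: none
Why: Sonogashira coupling, in which the electron-poor alkenyl triflate adds readily to zerovalent palladium and the copper acetylide of pent-1-yne (monovalent copper) delivers the alkynyl group under conditions that leave lactone and ester alone.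

Step 16
Reactants: 26 methyl (1R,6S,7R,8R)-3'-oxo-3-(pent-1-yn-1-yl)-7-propyl-3'H-spiro[bicyclo[4.2.0]oct-2-ene-8,1'-[2]benzofuran]-2-carboxylate
Product: 27 (1R,6S,7R,8R)-3'-oxo-3-(pent-1-yn-1-yl)-7-propyl-3'H-spiro[bicyclo[4.2.0]oct-2-ene-8,1'-[2]benzofuran]-2-carboxylic acid
Conditions: LiI, EtOAc, reflux; then 1 M HCl
Reagents that add atoms: none
Why: Nucleophilic O-demethylation (SN2 attack of iodide on the ester methyl group) is insensitive to crowding at the acyl carbon and cannot open the phthalide, whose alkyl oxygen sits on a tertiary carbon, so only the methyl ester is cleaved.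

Step 17
Reactants: 27 (1R,6S,7R,8R)-3'-oxo-3-(pent-1-yn-1-yl)-7-propyl-3'H-spiro[bicyclo[4.2.0]oct-2-ene-8,1'-[2]benzofuran]-2-carboxylic acid
Product: 28 target CNP0248594.2
Conditions: AgNO3 (10 mol %), acetone, rt, dark
Reagents that add atoms: none
Why: Silver-catalysed cycloisomerization of a (Z)-2-en-4-ynoic acid, in which monovalent silver activates the alkyne, the carboxyl oxygen attacks the proximal alkyne carbon anti to the metal in a 5-exo-dig closure, and protodemetalation leaves oxygen and propyl cis, that is the Z butylidene butenolide.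

**Compound list**

1 | 3-oxocyclobutane-1-carboxylic acid | O=C1CC(C(=O)O)C1 | starting material
2 | 3-bromocyclobutan-1-one | O=C1CC(Br)C1 | intermediate
3 | cyclobut-2-en-1-one | O=C1C=CC1 | intermediate
4 | methyl acetate | COC(C)=O | starting material
5 | acrolein (prop-2-enal) | C=CC=O | starting material
6 | lithium enolate of methyl acetate (not isolated) | [Li+].[O-]C(=C)OC | intermediate
7 | methyl 3-hydroxypent-4-enoate (racemic) | COC(=O)CC(O)C=C | intermediate
8 | methyl 3-oxopent-4-enoate | COC(=O)CC(=O)C=C | intermediate
9 | methyl (2Z)-3-[(tert-butyldimethylsilyl)oxy]penta-2,4-dienoate | COC(=O)/C=C(\O[Si](C)(C)C(C)(C)C)C=C | intermediate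
10 | methyl (1R,2R,6R)-3-[(tert-butyldimethylsilyl)oxy]-7-oxobicyclo[4.2.0]oct-3-ene-2-carboxylate (endo cycloadduct, not isolated) | COC(=O)[C@H]1C(O[Si](C)(C)C(C)(C)C)=CC[C@H]2C(=O)C[C@@H]12 | intermediate
11 | methyl (1R,6R)-3-hydroxy-7-oxobicyclo[4.2.0]oct-2-ene-2-carboxylate (enol form of the β-keto ester, cis-fused) | COC(=O)C2=C(O)CC[C@H]1C(=O)C[C@@H]21 | intermediate
12 | methyl (1R,6R)-3-methoxy-7-oxobicyclo[4.2.0]oct-2-ene-2-carboxylate | COC(=O)C2=C(OC)CC[C@H]1C(=O)C[C@@H]21 | intermediate
13 | potassium enolate of 12 (O on C7, C7=C8; not isolated) | COC(=O)C2=C(OC)CC[C@H]1C([O-])=C[C@@H]21.[K+] | intermediate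
14 | methyl (1R,6R)-3-methoxy-7-(trifluoromethylsulfonyloxy)bicyclo[4.2.0]octa-2,7-diene-2-carboxylate | COC(=O)C2=C(OC)CC[C@H]1C(OS(=O)(=O)C(F)(F)F)=C[C@@H]21 | intermediate
15 | methyl (1R,6R)-3-methoxy-7-propylbicyclo[4.2.0]octa-2,7-diene-2-carboxylate | COC(=O)C2=C(OC)CC[C@H]1C(CCC)=C[C@@H]21 | intermediate
16 | methyl (1R,6S,7S,8S)-8-(9-borabicyclo[3.3.1]nonan-9-yl)-3-methoxy-7-propylbicyclo[4.2.0]oct-2-ene-2-carboxylate (boron on the convex face, not isolated) | COC(=O)C2=C(OC)CC[C@H]1[C@@H](CCC)[C@H](B3C4CCCC3CCC4)[C@@H]21 | intermediate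
17 | methyl (1R,6S,7R,8S)-8-hydroxy-3-methoxy-7-propylbicyclo[4.2.0]oct-2-ene-2-carboxylate (OH convex, propyl concave) | COC(=O)C2=C(OC)CC[C@H]1[C@@H](CCC)[C@H](O)[C@@H]21 | intermediate
18 | methyl (1R,6S,7R)-3-methoxy-8-oxo-7-propylbicyclo[4.2.0]oct-2-ene-2-carboxylate | COC(=O)C2=C(OC)CC[C@H]1[C@@H](CCC)C(=O)[C@@H]21 | intermediate
19 | methyl 2-iodobenzoate | COC(=O)c1ccccc1I | starting material
20 | 2-(methoxycarbonyl)phenylmagnesium chloride, LiCl complex (not isolated) | COC(=O)c1ccccc1[Mg]Cl | intermediate
21 | chloromagnesium alkoxide of methyl 2-[(1R,6S,7R,8R)-8-hydroxy-3-methoxy-2-(methoxycarbonyl)-7-propylbicyclo[4.2.0]oct-2-en-8-yl]benzoate (not isolated) | COC(=O)C2=C(OC)CC[C@H]1[C@@H](CCC)[C@](O[Mg]Cl)(c3ccccc3C(=O)OC)[C@@H]21 | intermediate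
22 | methyl (1R,6S,7R,8R)-3-methoxy-3'-oxo-7-propyl-3'H-spiro[bicyclo[4.2.0]oct-2-ene-8,1'-[2]benzofuran]-2-carboxylate | COC(=O)C2=C(OC)CC[C@H]1[C@@H](CCC)[C@@]3(OC(=O)c4ccccc43)[C@@H]21 | intermediate
23 | methyl (1R,6S,7R,8R)-3-hydroxy-3'-oxo-7-propyl-3'H-spiro[bicyclo[4.2.0]oct-2-ene-8,1'-[2]benzofuran]-2-carboxylate (enol form) | COC(=O)C2=C(O)CC[C@H]1[C@@H](CCC)[C@@]3(OC(=O)c4ccccc43)[C@@H]21 | intermediate
24 | methyl (1R,6S,7R,8R)-3'-oxo-7-propyl-3-(trifluoromethylsulfonyloxy)-3'H-spiro[bicyclo[4.2.0]oct-2-ene-8,1'-[2]benzofuran]-2-carboxylate | COC(=O)C2=C(OS(=O)(=O)C(F)(F)F)CC[C@H]1[C@@H](CCC)[C@@]3(OC(=O)c4ccccc43)[C@@H]21 | intermediate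
25 | pent-1-yne | CCCC#C | starting material
26 | methyl (1R,6S,7R,8R)-3'-oxo-3-(pent-1-yn-1-yl)-7-propyl-3'H-spiro[bicyclo[4.2.0]oct-2-ene-8,1'-[2]benzofuran]-2-carboxylate | COC(=O)C2=C(C#CCCC)CC[C@H]1[C@@H](CCC)[C@@]3(OC(=O)c4ccccc43)[C@@H]21 | intermediate
27 | (1R,6S,7R,8R)-3'-oxo-3-(pent-1-yn-1-yl)-7-propyl-3'H-spiro[bicyclo[4.2.0]oct-2-ene-8,1'-[2]benzofuran]-2-carboxylic acid | OC(=O)C2=C(C#CCCC)CC[C@H]1[C@@H](CCC)[C@@]3(OC(=O)c4ccccc43)[C@@H]21 | intermediate
28 | CNP0248594.2: the (1R,6S,7R,8R) spiro[bicyclo[4.2.0]oct-2-ene-8,1'-[2]benzofuran]-3'-one with propyl on C7 and a (Z)-5-butylidenefuran-2(5H)-one fused across C2–C3 (lactone C=O on C2, ylidene carbon on C3) | CCC/C=C1\OC(=O)C2=C1CC[C@H]1[C@@H](CCC)[C@@]3(OC(=O)c4ccccc43)[C@@H]21 | target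

**Count**

Total: 17 steps. Longest linear sequence: 15 steps (steps 3 to 17, from methyl acetate and acrolein). The cyclobutenone arm (steps 1 and 2) joins at step 6.

**The three steps most likely to fail, each with a fallback**

The first risk lies in the cycloaddition of step 6. The strongly Lewis-acidic catalyst may desilylate the diene, or may divert the reaction into a stepwise Mukaiyama–Michael addition that does not close the ring, or enantiofacial control may be poor with this untested diene. The fallback sets out from 3 and 9 and leaves the Lewis acid out (toluene, rt to 45 °C), relying on ring strain alone for the same [4+2]. This would give 10 together with its mirror image, methyl (1S,2S,6S)-3-[(tert-butyldimethylsilyl)oxy]-7-oxobicyclo[4.2.0]oct-3-ene-2-carboxylate F1. The acid hydrolysis used in step 6 then turns 10 into 11 and F1 into methyl (1S,6S)-3-hydroxy-7-oxobicyclo[4.2.0]oct-2-ene-2-carboxylate F2. The methylation of step 7 gives 12 together with methyl (1S,6S)-3-methoxy-7-oxobicyclo[4.2.0]oct-2-ene-2-carboxylate F3. Preparative chromatography on a chiral stationary phase removes F3, and the route is rejoined at 12.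

The second risk lies in the aryl addition of step 12. The basic arylmagnesium reagent may enolize 18 instead of adding to it, which would return ketone or scramble the contra-thermodynamic C7 centre. The fallback sets out from 18 and 19 and uses a Nozaki–Hiyama–Kishi-type Barbier reaction (CrCl2, NiCl2 cat., DMF, rt). Nickel activates the C–I bond and hands the aryl group to chromium, and the non-basic arylchromium species (trivalent chromium), formed in the presence of the ketone, should add from the same convex face. Aqueous work-up should give methyl 2-[(1R,6S,7R,8R)-8-hydroxy-3-methoxy-2-(methoxycarbonyl)-7-propylbicyclo[4.2.0]oct-2-en-8-yl]benzoate F4. The hydroxy ester F4 is lactonized with catalytic TsOH in toluene, and the route is rejoined at 22.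

The third risk lies in the O-methylation of step 7. Methylation may go partly to carbon at C2, or the basic medium may trigger aldol chemistry of the cyclobutanone. The fallback sets out from 11 and works under acid: HC(OMe)3, TsOH (cat.), MeOH, rt. The β-keto ester should give the conjugated methyl enol ether while the strained ketone is ketalized, giving methyl (1R,6R)-3,7,7-trimethoxybicyclo[4.2.0]oct-2-ene-2-carboxylate F5. PPTS in wet acetone should then hydrolyse only the ketal of F5, since the vinylogous carbonate needs much stronger acid, and the route is rejoined at 12.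

**Further compounds**

F1 | step 6 | methyl (1S,2S,6S)-3-[(tert-butyldimethylsilyl)oxy]-7-oxobicyclo[4.2.0]oct-3-ene-2-carboxylate | COC(=O)[C@@H]1C(O[Si](C)(C)C(C)(C)C)=CC[C@@H]2C(=O)C[C@H]12
F2 | step 6 | methyl (1S,6S)-3-hydroxy-7-oxobicyclo[4.2.0]oct-2-ene-2-carboxylate | COC(=O)C2=C(O)CC[C@@H]1C(=O)C[C@H]21
F3 | step 6 | methyl (1S,6S)-3-methoxy-7-oxobicyclo[4.2.0]oct-2-ene-2-carboxylate | COC(=O)C2=C(OC)CC[C@@H]1C(=O)C[C@H]21
F4 | step 12 | methyl 2-[(1R,6S,7R,8R)-8-hydroxy-3-methoxy-2-(methoxycarbonyl)-7-propylbicyclo[4.2.0]oct-2-en-8-yl]benzoate | COC(=O)C2=C(OC)CC[C@H]1[C@@H](CCC)[C@](O)(c3ccccc3C(=O)OC)[C@@H]21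
F5 | step 7 | methyl (1R,6R)-3,7,7-trimethoxybicyclo[4.2.0]oct-2-ene-2-carboxylate | COC(=O)C2=C(OC)CC[C@H]1C(OC)(OC)C[C@@H]21
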